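**Strategy.** The 15-membered lactone (O1, C1–C14) is closed at its alkyl C–O bond: the C1 carboxylate of a linear seco acid displaces the activated C14 hydroxyl (Mitsunobu macrolactonisation), forming O1–C14 with inversion. The step exploits C14 as the lone free secondary carbinol between C13H2 and the silyloxy-bearing C15: the erythro 14,15-relationship, which matched Felkin-type allylboration of an α-silyloxy aldehyde delivers directly, is converted into the natural threo array as the ring closes. The precursor already carries the 11,12-trans vinyl epoxide, both ring E-olefins (joined by cross-metathesis) and TBS ethers at O7, O8, O15 and O18; the diene side chain follows by Julia–Kocienski olefination.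

Key step: step 18

Remark: positions are numbered as in the natural product (C1 = lactone carbonyl, O1 = ring oxygen, C14 = ring carbinol carbon, C15–C23 = side chain); TBS = tert-butyldimethylsilyl; compounds 1, 2, 5, 11, 27 and 28 are taken as catalogue compounds.

**Fragment C1–C5 (acyl unit)**

Step 1
Reactants: 1 4-benzyloxazolidin-2-one (one antipode, selected for 3S in step 2); 2 (E)-but-2-enoyl chloride
Product: 3 4-benzyl-3-[(E)-but-2-enoyl]oxazolidin-2-one
Conditions: n-BuLi, THF, −78 °C; then 2, −78 to 0 °C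
Reagents that add atoms: none
Why: N-acylation of the lithiated oxazolidinone by the acid chloride (imide formation with a chiral auxiliary); no stereocentre is formed.

Step 2
Reactants: 3 4-benzyl-3-[(E)-but-2-enoyl]oxazolidin-2-one
Product: 4 4-benzyl-3-[(S)-3-methylhex-5-enoyl]oxazolidin-2-one
Conditions: TiCl4 (1.1 equiv), allylSiMe3 (2 equiv), CH2Cl2, −78 °C
Reagents that add atoms: allyltrimethylsilane, C=CC[Si](C)(C)C
Why: Hosomi–Sakurai conjugate allylation of the TiCl4-chelated syn-s-cis imide, in which the allylsilane should add to C3 on the face opposite the C4 benzyl group and so, with the selected enantiomer of the auxiliary, set 3S.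

**Fragment C6–C9 (diol unit) and its union with C1–C5**

Step 3
Reactants: 5 dimethyl (4R,5R)-2,2-dimethyl-1,3-dioxolane-4,5-dicarboxylate
Product: 7 (4S,5S)-2,2-dimethyl-4,5-divinyl-1,3-dioxolane, via dioxolane dialdehyde 6 (not isolated)
Conditions: iBu2AlH (2.1 equiv), toluene, −78 °C; then Ph3P=CH2 (from Ph3PCH3Br, KN(SiMe3)2), THF, −78 °C to rt
Reagents that add atoms: methyltriphenylphosphonium bromide, C[P+](c1ccccc1)(c1ccccc1)c1ccccc1.[Br-]
Why: Half-reduction of both esters to aluminium hemiacetals and Wittig methylenation in the same flask avoids isolating the labile dialdehyde, and the two tartrate-derived stereocentres (the future C7 and C8) are not touched.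

Step 4
Reactants: 7 (4S,5S)-2,2-dimethyl-4,5-divinyl-1,3-dioxolane
Product: 8 (3S,4S)-hexa-1,5-diene-3,4-diol
Conditions: 1 M aq. HCl, MeOH, rt; then NaHCO3
Reagents that add atoms: none
Why: Acid-catalysed acetal hydrolysis, removing the acetonide early because acid cannot be used once the vinyl epoxide is present.

Step 5
Reactants: 8 (3S,4S)-hexa-1,5-diene-3,4-diol
Product: 9 (3S,4S)-3,4-bis(tert-butyldimethylsilyloxy)hexa-1,5-diene
Conditions: TBSOTf (2.5 equiv), 2,6-lutidine, CH2Cl2, 0 °C
Reagents that add atoms: tert-butyldimethylsilyl trifluoromethanesulfonate, CC(C)(C)[Si](C)(C)OS(=O)(=O)C(F)(F)F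
Why: Silylation of both allylic hydroxyls with the reactive silyl triflate gives fluoride-labile protection compatible with the final vinyl epoxide.

Step 6
Reactants: 4 4-benzyl-3-[(S)-3-methylhex-5-enoyl]oxazolidin-2-one; 9 (3S,4S)-3,4-bis(tert-butyldimethylsilyloxy)hexa-1,5-diene
Product: 10 4-benzyl-3-[(3S,5E,7S,8S)-7,8-bis(tert-butyldimethylsilyloxy)-3-methyldeca-5,9-dienoyl]oxazolidin-2-one (C1–C10 fragment)
Conditions: second-generation Grubbs catalyst (5 mol%), 9 (4 equiv), CH2Cl2, 40 °C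
Reagents that add atoms: none
Why: Olefin cross-metathesis of the unhindered terminal alkene of 4 with one vinyl group of the C2-symmetric diene used in excess; the bulky allylic silyl ethers slow homodimerisation of 9 and the thermodynamically favoured E-olefin (C5=C6) is expected.

**Fragment C10–C18 (vinyl epoxide)**

Step 7
Reactants: 11 (S)-5-(trityloxymethyl)dihydrofuran-2(3H)-one
Product: 12 (3R,5S)-3-methyl-5-(trityloxymethyl)dihydrofuran-2(3H)-one
Conditions: LiN(iPr)2, THF, −78 °C; then MeI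
Reagents that add atoms: iodomethane, CI
Why: Enolate alkylation of the γ-lactone on the face anti to the bulky C5 trityloxymethyl group should give the trans-3,5-disubstituted lactone and thereby C17 (R) relative to C15 (S).

Step 8
Reactants: 12 (3R,5S)-3-methyl-5-(trityloxymethyl)dihydrofuran-2(3H)-one
Product: 13 (2R,4S)-2-methyl-5-(trityloxy)pentane-1,4-diol
Conditions: LiAlH4, THF, 0 °C
Reagents that add atoms: none
Why: Hydride reduction of the lactone opens it to the 1,4-diol (C18 and C15 hydroxyls) without touching either stereocentre.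

Step 9
Reactants: 13 (2R,4S)-2-methyl-5-(trityloxy)pentane-1,4-diol
Product: 14 (2S,4R)-2,5-bis(tert-butyldimethylsilyloxy)-4-methyl-1-(trityloxy)pentane
Conditions: TBSOTf (2.5 equiv), 2,6-lutidine, CH2Cl2, −78 to 0 °C
Reagents that add atoms: tert-butyldimethylsilyl trifluoromethanesulfonate, CC(C)(C)[Si](C)(C)OS(=O)(=O)C(F)(F)F
Why: Bis-silylation protects O15 (kept to the end) and O18 (primary, to be released selectively later) under buffered conditions that leave the trityl ether intact.

Step 10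
Reactants: 14 (2S,4R)-2,5-bis(tert-butyldimethylsilyloxy)-4-methyl-1-(trityloxy)pentane
Product: 15 (2S,4R)-2,5-bis(tert-butyldimethylsilyloxy)-4-methylpentan-1-ol
Conditions: BCl3 (1 M in CH2Cl2, 1.5 equiv), CH2Cl2, −30 °C; then MeOH
Reagents that add atoms: none
Why: Lewis-acid ionisation of the trityl ether, which is far more labile than TBS ethers toward BCl3 at low temperature, should free the primary C14 hydroxyl selectively.

Step 11
Reactants: 15 (2S,4R)-2,5-bis(tert-butyldimethylsilyloxy)-4-methylpentan-1-ol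
Product: 16 (2S,4R)-2,5-bis(tert-butyldimethylsilyloxy)-4-methylpentanal
Conditions: Dess–Martin periodinane, NaHCO3, CH2Cl2, 0 °C to rt
Reagents that add atoms: none
Why: Buffered Dess–Martin oxidation gives the α-silyloxy aldehyde under non-epimerising conditions; it is used directly.

Step 12
Reactants: 16 (2S,4R)-2,5-bis(tert-butyldimethylsilyloxy)-4-methylpentanal
Product: 17 (4R,5S,7R)-5,8-bis(tert-butyldimethylsilyloxy)-7-methyloct-1-en-4-ol
Conditions: (4S,5S)-diisopropyl 2-allyl-1,3,2-dioxaborolane-4,5-dicarboxylate, 4 Å molecular sieves, toluene, −78 °C; then 1 M aq. NaOH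
Reagents that add atoms: (4S,5S)-diisopropyl 2-allyl-1,3,2-dioxaborolane-4,5-dicarboxylate, C=CCB1O[C@H](C(=O)OC(C)C)[C@@H](C(=O)OC(C)C)O1
Why: Asymmetric allylboration through a chair Zimmerman–Traxler transition state, in which the (S,S)-tartrate reagent delivers allyl to the aldehyde Re face in agreement with the Felkin–Anh preference of the α-silyloxy aldehyde (matched pair), should set 14R, erythro to C15.

Step 13
Reactants: 17 (4R,5S,7R)-5,8-bis(tert-butyldimethylsilyloxy)-7-methyloct-1-en-4-ol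
Product: 18 (2E,5R,6S,8R)-6,9-bis(tert-butyldimethylsilyloxy)-5-hydroxy-8-methylnon-2-enal
Conditions: (E)-but-2-enal (5 equiv), second-generation Hoveyda–Grubbs catalyst (5 mol%), CH2Cl2, 40 °C
Reagents that add atoms: (E)-but-2-enal, C/C=C/C=O
Why: Cross-metathesis of an unhindered terminal olefin with an electron-poor enal partner is selective for the cross product and should give the E-enal (C11=C12, C10 aldehyde).

Step 14
Reactants: 18 (2E,5R,6S,8R)-6,9-bis(tert-butyldimethylsilyloxy)-5-hydroxy-8-methylnon-2-enal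
Product: 19 (2R,3S)-3-[(2R,3S,5R)-3,6-bis(tert-butyldimethylsilyloxy)-2-hydroxy-5-methylhexyl]oxirane-2-carbaldehyde
Conditions: (R)-2-{bis[3,5-bis(trifluoromethyl)phenyl](trimethylsilyloxy)methyl}pyrrolidine (10 mol%), 35% aq. H2O2 (1.3 equiv), CH2Cl2, rt
Reagents that add atoms: hydrogen peroxide, OO
Why: Organocatalytic iminium epoxidation (diarylprolinol silyl ether/H2O2), in which hydroperoxide adds to C12 on the olefin face opposite the diaryl(silyloxy)methyl group of the E-iminium ion and the enamine then closes the trans-epoxide, should give the (2R,3S)-epoxy aldehyde (11S,12S in the target) under catalyst control.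

Step 15
Reactants: 19 (2R,3S)-3-[(2R,3S,5R)-3,6-bis(tert-butyldimethylsilyloxy)-2-hydroxy-5-methylhexyl]oxirane-2-carbaldehyde
Product: 20 (2R,3S,5R)-3,6-bis(tert-butyldimethylsilyloxy)-5-methyl-1-[(2S,3S)-3-vinyloxiran-2-yl]hexan-2-ol (C10–C18 fragment)
Conditions: Ph3PCH3Br, KN(SiMe3)2 (2.2 equiv ylide), THF, 0 °C; then 19, −78 to 0 °C
Reagents that add atoms: methyltriphenylphosphonium bromide, C[P+](c1ccccc1)(c1ccccc1)c1ccccc1.[Br-]
Why: Wittig methylenation of the epoxy aldehyde at low temperature gives the vinyl epoxide without epimerising C11; the extra equivalent of ylide only deprotonates the C14 hydroxyl reversibly.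

**Fragment union and seco acid**

Step 16
Reactants: 20 (2R,3S,5R)-3,6-bis(tert-butyldimethylsilyloxy)-5-methyl-1-[(2S,3S)-3-vinyloxiran-2-yl]hexan-2-ol; 10 4-benzyl-3-[(3S,5E,7S,8S)-7,8-bis(tert-butyldimethylsilyloxy)-3-methyldeca-5,9-dienoyl]oxazolidin-2-one
Product: 21 4-benzyl-3-[(3S,5E,7S,8S,9E,11S,12S,14R,15S,17R)-7,8,15,18-tetrakis(tert-butyldimethylsilyloxy)-11,12-epoxy-14-hydroxy-3,17-dimethyloctadeca-5,9-dienoyl]oxazolidin-2-one (C1–C18 seco imide)
Conditions: 10 (2 equiv), second-generation Hoveyda–Grubbs catalyst (10 mol%, in portions), 1,4-benzoquinone (10 mol%), CH2Cl2, 40 °C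
Reagents that add atoms: none
Why: Cross-metathesis between the vinyl epoxide and the remaining vinyl group of 10 forms C9=C10; both partners homodimerise slowly, the internal C5=C6 olefin is shielded by its allylic silyl ether, and the E-isomer is expected.

Step 17
Reactants: 21 C1–C18 seco imide
Product: 22 (3S,5E,7S,8S,9E,11S,12S,14R,15S,17R)-7,8,15,18-tetrakis(tert-butyldimethylsilyloxy)-11,12-epoxy-14-hydroxy-3,17-dimethyloctadeca-5,9-dienoic acid (seco acid)
Conditions: LiOH, 30% aq. H2O2, THF/H2O (3:1), 0 °C; then aq. Na2SO3, pH 4 phosphate buffer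
Reagents that add atoms: hydrogen peroxide, OO
Why: Hydroperoxide attacks the exocyclic imide carbonyl selectively, releasing the acid and the auxiliary under cold, mildly basic conditions that silyl ethers and the vinyl epoxide should tolerate.

**Ring closure and completion**

Step 18
Reactants: 22 seco acid
Product: 24 (3S,5E,7S,8S,9E,11S,12S,14S)-14-[(1S,3R)-1,4-bis(tert-butyldimethylsilyloxy)-3-methylbutyl]-7,8-bis(tert-butyldimethylsilyloxy)-11,12-epoxy-3-methyltetradeca-5,9-dien-14-olide (15-membered lactone), via C14 alkoxyphosphonium carboxylate 23 (not isolated)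
Conditions: PPh3 (8 equiv), DIAD (8 equiv), toluene, 0 °C to rt, slow addition of 22 (final concentration about 1 mM)
Reagents that add atoms: none
Why: The PPh3/DIAD betaine deprotonates the C1 acid and converts the only free hydroxyl (C14) into the alkoxyphosphonium ion 23, whose carboxylate attacks C14 intramolecularly in an SN2 displacement that expels Ph3PO. The closest known reaction type is the Mitsunobu macrolactonisation of ω-hydroxy acids with inversion at a secondary carbinol. The single ring formed is the 15-membered lactone, closed in a 15-exo-tet mode (O1 attacks C14, the leaving group lying outside the ring). The only stereocentre affected is C14, whose S configuration should result from inversion of the 14R carbinol installed in step 12; C15 and the epoxide carbons are untouched. The step needs substitution to outrun E2 elimination toward C13, retention through an acyloxyphosphonium pathway and oligomerisation; slow addition at high dilution, the non-basic medium, the absence of any other free hydroxyl and the electron-withdrawing C15 silyloxy group (which disfavours ionisation at C14) are relied on for this.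

Step 19
Reactants: 24 15-membered lactone (O7, O8, O15, O18 silylated)
Product: 25 (3S,5E,7S,8S,9E,11S,12S,14S)-7,8-bis(tert-butyldimethylsilyloxy)-14-[(1S,3R)-1-(tert-butyldimethylsilyloxy)-4-hydroxy-3-methylbutyl]-11,12-epoxy-3-methyltetradeca-5,9-dien-14-olide
Conditions: HF·pyridine, excess pyridine, THF, 0 °C
Reagents that add atoms: none
Why: Buffered HF·pyridine cleaves the unhindered primary TBS ether (O18) much faster than the three hindered secondary ones.

Step 20
Reactants: 25 C18 alcohol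
Product: 26 (3S,5E,7S,8S,9E,11S,12S,14S)-7,8-bis(tert-butyldimethylsilyloxy)-14-[(1S,3R)-1-(tert-butyldimethylsilyloxy)-3-methyl-4-oxobutyl]-11,12-epoxy-3-methyltetradeca-5,9-dien-14-olide
Conditions: Dess–Martin periodinane, NaHCO3, CH2Cl2, 0 °C to rt
Reagents that add atoms: none
Why: Buffered Dess–Martin oxidation gives the α-methyl aldehyde (C18) without epimerising C17 or disturbing the vinyl epoxide.

Step 21
Reactants: 27 (E)-pent-3-en-1-ol; 28 1-phenyl-1H-tetrazole-5-thiol
Product: 29 5-[(E)-pent-3-enylsulfanyl]-1-phenyl-1H-tetrazole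
Conditions: PPh3, DIAD, THF, 0 °C to rt
Reagents that add atoms: none
Why: Mitsunobu thioetherification of a primary alcohol with the acidic tetrazole thiol.

Step 22
Reactants: 29 5-[(E)-pent-3-enylsulfanyl]-1-phenyl-1H-tetrazole
Product: 30 5-[(E)-pent-3-enylsulfonyl]-1-phenyl-1H-tetrazole
Conditions: (NH4)6Mo7O24·4H2O (10 mol%), 30% aq. H2O2, EtOH, 0 °C to rt
Reagents that add atoms: hydrogen peroxide, OO
Why: Molybdate-catalysed oxidation takes the sulfide to the sulfone without epoxidising the isolated E-olefin.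

Step 23
Reactants: 26 C18 aldehyde; 30 5-[(E)-pent-3-enylsulfonyl]-1-phenyl-1H-tetrazole
Product: 31 7,8,15-tris-O-(tert-butyldimethylsilyl)iriomoteolide 3a
Conditions: 30, KN(SiMe3)2, DME, −78 °C; then 26, −78 °C to rt
Reagents that add atoms: none
Why: Julia–Kocienski olefination (addition of the metalated phenyltetrazolyl sulfone, Smiles rearrangement, loss of SO2 and tetrazolate) with an α-branched aldehyde and potassium counter-ion in DME should give the E-olefin C18=C19, the pre-formed anion sparing the lactone.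

Step 24
Reactants: 31 7,8,15-tris-O-(tert-butyldimethylsilyl)iriomoteolide 3a
Product: 32 iriomoteolide 3a
Conditions: Bu4NF, AcOH (1:1), THF, 0 °C to rt
Reagents that add atoms: none
Why: Fluoride cleaves the three secondary silyl ethers, and acetic acid buffering suppresses migration of the lactone acyl group to O15 and base-induced opening of the vinyl epoxide.

**Compound list**

1 | 4-benzyloxazolidin-2-one (one antipode; configuration of the auxiliary not encoded in the SMILES of 1, 3, 4, 10 and 21) | O=C1NC(Cc2ccccc2)CO1 | starting material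
2 | (E)-but-2-enoyl chloride | C/C=C/C(Cl)=O | starting material
3 | 4-benzyl-3-[(E)-but-2-enoyl]oxazolidin-2-one | C/C=C/C(=O)N1C(Cc2ccccc2)COC1=O | intermediate
4 | 4-benzyl-3-[(S)-3-methylhex-5-enoyl]oxazolidin-2-one | C=CC[C@H](C)CC(=O)N1C(Cc2ccccc2)COC1=O | intermediate
5 | dimethyl (4R,5R)-2,2-dimethyl-1,3-dioxolane-4,5-dicarboxylate | COC(=O)[C@@H]1OC(C)(C)O[C@H]1C(=O)OC | starting material
6 | (4R,5R)-2,2-dimethyl-1,3-dioxolane-4,5-dicarbaldehyde | O=C[C@@H]1OC(C)(C)O[C@H]1C=O | intermediate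
7 | (4S,5S)-2,2-dimethyl-4,5-divinyl-1,3-dioxolane | C=C[C@@H]1OC(C)(C)O[C@H]1C=C | intermediate
8 | (3S,4S)-hexa-1,5-diene-3,4-diol | C=C[C@H](O)[C@@H](O)C=C | intermediate
9 | (3S,4S)-3,4-bis(tert-butyldimethylsilyloxy)hexa-1,5-diene | C=C[C@H](O[Si](C)(C)C(C)(C)C)[C@@H](O[Si](C)(C)C(C)(C)C)C=C | intermediate
10 | 4-benzyl-3-[(3S,5E,7S,8S)-7,8-bis(tert-butyldimethylsilyloxy)-3-methyldeca-5,9-dienoyl]oxazolidin-2-one | C=C[C@H](O[Si](C)(C)C(C)(C)C)[C@@H](O[Si](C)(C)C(C)(C)C)/C=C/C[C@H](C)CC(=O)N1C(Cc2ccccc2)COC1=O | intermediate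
11 | (S)-5-(trityloxymethyl)dihydrofuran-2(3H)-one | O=C1CC[C@@H](COC(c2ccccc2)(c2ccccc2)c2ccccc2)O1 | starting material
12 | (3R,5S)-3-methyl-5-(trityloxymethyl)dihydrofuran-2(3H)-one | O=C1[C@H](C)C[C@@H](COC(c2ccccc2)(c2ccccc2)c2ccccc2)O1 | intermediate
13 | (2R,4S)-2-methyl-5-(trityloxy)pentane-1,4-diol | OC[C@H](C)C[C@H](O)COC(c1ccccc1)(c1ccccc1)c1ccccc1 | intermediate
14 | (2S,4R)-2,5-bis(tert-butyldimethylsilyloxy)-4-methyl-1-(trityloxy)pentane | CC(C)(C)[Si](C)(C)OC[C@H](C)C[C@H](O[Si](C)(C)C(C)(C)C)COC(c1ccccc1)(c1ccccc1)c1ccccc1 | intermediate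
15 | (2S,4R)-2,5-bis(tert-butyldimethylsilyloxy)-4-methylpentan-1-ol | CC(C)(C)[Si](C)(C)OC[C@H](C)C[C@H](O[Si](C)(C)C(C)(C)C)CO | intermediate
16 | (2S,4R)-2,5-bis(tert-butyldimethylsilyloxy)-4-methylpentanal | CC(C)(C)[Si](C)(C)OC[C@H](C)C[C@H](O[Si](C)(C)C(C)(C)C)C=O | intermediate
17 | (4R,5S,7R)-5,8-bis(tert-butyldimethylsilyloxy)-7-methyloct-1-en-4-ol | CC(C)(C)[Si](C)(C)OC[C@H](C)C[C@H](O[Si](C)(C)C(C)(C)C)[C@H](O)CC=C | intermediate
18 | (2E,5R,6S,8R)-6,9-bis(tert-butyldimethylsilyloxy)-5-hydroxy-8-methylnon-2-enal | CC(C)(C)[Si](C)(C)OC[C@H](C)C[C@H](O[Si](C)(C)C(C)(C)C)[C@H](O)C/C=C/C=O | intermediate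
19 | (2R,3S)-3-[(2R,3S,5R)-3,6-bis(tert-butyldimethylsilyloxy)-2-hydroxy-5-methylhexyl]oxirane-2-carbaldehyde | CC(C)(C)[Si](C)(C)OC[C@H](C)C[C@H](O[Si](C)(C)C(C)(C)C)[C@H](O)C[C@@H]1O[C@H]1C=O | intermediate
20 | (2R,3S,5R)-3,6-bis(tert-butyldimethylsilyloxy)-5-methyl-1-[(2S,3S)-3-vinyloxiran-2-yl]hexan-2-ol | CC(C)(C)[Si](C)(C)OC[C@H](C)C[C@H](O[Si](C)(C)C(C)(C)C)[C@H](O)C[C@@H]1O[C@H]1C=C | intermediate
21 | 4-benzyl-3-[(3S,5E,7S,8S,9E,11S,12S,14R,15S,17R)-7,8,15,18-tetrakis(tert-butyldimethylsilyloxy)-11,12-epoxy-14-hydroxy-3,17-dimethyloctadeca-5,9-dienoyl]oxazolidin-2-one | CC(C)(C)[Si](C)(C)OC[C@H](C)C[C@H](O[Si](C)(C)C(C)(C)C)[C@H](O)C[C@@H]1O[C@H]1/C=C/[C@H](O[Si](C)(C)C(C)(C)C)[C@@H](O[Si](C)(C)C(C)(C)C)/C=C/C[C@H](C)CC(=O)N2C(Cc3ccccc3)COC2=O | intermediate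
22 | (3S,5E,7S,8S,9E,11S,12S,14R,15S,17R)-7,8,15,18-tetrakis(tert-butyldimethylsilyloxy)-11,12-epoxy-14-hydroxy-3,17-dimethyloctadeca-5,9-dienoic acid | CC(C)(C)[Si](C)(C)OC[C@H](C)C[C@H](O[Si](C)(C)C(C)(C)C)[C@H](O)C[C@@H]1O[C@H]1/C=C/[C@H](O[Si](C)(C)C(C)(C)C)[C@@H](O[Si](C)(C)C(C)(C)C)/C=C/C[C@H](C)CC(=O)O | intermediate
23 | C14 O-triphenylphosphonium carboxylate of 22 | CC(C)(C)[Si](C)(C)OC[C@H](C)C[C@H](O[Si](C)(C)C(C)(C)C)[C@H](O[P+](c1ccccc1)(c1ccccc1)c1ccccc1)C[C@@H]1O[C@H]1/C=C/[C@H](O[Si](C)(C)C(C)(C)C)[C@@H](O[Si](C)(C)C(C)(C)C)/C=C/C[C@H](C)CC(=O)[O-] | intermediate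
24 | (3S,5E,7S,8S,9E,11S,12S,14S)-14-[(1S,3R)-1,4-bis(tert-butyldimethylsilyloxy)-3-methylbutyl]-7,8-bis(tert-butyldimethylsilyloxy)-11,12-epoxy-3-methyltetradeca-5,9-dien-14-olide | CC(C)(C)[Si](C)(C)OC[C@H](C)C[C@H](O[Si](C)(C)C(C)(C)C)[C@@H]1C[C@@H]2O[C@H]2/C=C/[C@H](O[Si](C)(C)C(C)(C)C)[C@@H](O[Si](C)(C)C(C)(C)C)/C=C/C[C@H](C)CC(=O)O1 | intermediate
25 | (3S,5E,7S,8S,9E,11S,12S,14S)-7,8-bis(tert-butyldimethylsilyloxy)-14-[(1S,3R)-1-(tert-butyldimethylsilyloxy)-4-hydroxy-3-methylbutyl]-11,12-epoxy-3-methyltetradeca-5,9-dien-14-olide | OC[C@H](C)C[C@H](O[Si](C)(C)C(C)(C)C)[C@@H]1C[C@@H]2O[C@H]2/C=C/[C@H](O[Si](C)(C)C(C)(C)C)[C@@H](O[Si](C)(C)C(C)(C)C)/C=C/C[C@H](C)CC(=O)O1 | intermediate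
26 | (3S,5E,7S,8S,9E,11S,12S,14S)-7,8-bis(tert-butyldimethylsilyloxy)-14-[(1S,3R)-1-(tert-butyldimethylsilyloxy)-3-methyl-4-oxobutyl]-11,12-epoxy-3-methyltetradeca-5,9-dien-14-olide | O=C[C@H](C)C[C@H](O[Si](C)(C)C(C)(C)C)[C@@H]1C[C@@H]2O[C@H]2/C=C/[C@H](O[Si](C)(C)C(C)(C)C)[C@@H](O[Si](C)(C)C(C)(C)C)/C=C/C[C@H](C)CC(=O)O1 | intermediate
27 | (E)-pent-3-en-1-ol | C/C=C/CCO | starting material
28 | 1-phenyl-1H-tetrazole-5-thiol | Sc1nnnn1-c1ccccc1 | starting material
29 | 5-[(E)-pent-3-enylsulfanyl]-1-phenyl-1H-tetrazole | C/C=C/CCSc1nnnn1-c1ccccc1 | intermediate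
30 | 5-[(E)-pent-3-enylsulfonyl]-1-phenyl-1H-tetrazole | C/C=C/CCS(=O)(=O)c1nnnn1-c1ccccc1 | intermediate
31 | 7,8,15-tris-O-(tert-butyldimethylsilyl)iriomoteolide 3a | C/C=C/C/C=C/[C@H](C)C[C@H](O[Si](C)(C)C(C)(C)C)[C@@H]1C[C@@H]2O[C@H]2/C=C/[C@H](O[Si](C)(C)C(C)(C)C)[C@@H](O[Si](C)(C)C(C)(C)C)/C=C/C[C@H](C)CC(=O)O1 | intermediate
32 | iriomoteolide 3a | C/C=C/C/C=C/[C@H](C)C[C@H](O)[C@@H]1C[C@@H]2O[C@H]2/C=C/[C@H](O)[C@@H](O)/C=C/C[C@H](C)CC(=O)O1 | target

**Step count.** Total: 24 steps. Longest linear sequence: 16 steps (11 to 32 through steps 7–20, 23 and 24).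

**Steps most likely to fail, with fallbacks**

Step 18 (Mitsunobu macrolactonisation). The alkoxyphosphonium ion at the hindered C14, deactivated by the neighbouring silyloxy carbon, may be displaced too slowly. Elimination toward C13, attack through an acyloxyphosphonium species (retention at C14) or intermolecular esterification could then take over. The fallback separates activation from displacement while closing the same bond. It sets out from 22: chloromethanesulfonyl chloride (2.2 equiv) and pyridine, followed by aqueous NaHCO3 hydrolysis of the mixed carboxylic–sulfonic anhydride, would give (3S,5E,7S,8S,9E,11S,12S,14R,15S,17R)-7,8,15,18-tetrakis(tert-butyldimethylsilyloxy)-14-(chloromethanesulfonyloxy)-11,12-epoxy-3,17-dimethyloctadeca-5,9-dienoic acid F1. Its caesium carboxylate (Cs2CO3, 18-crown-6, toluene/DMF, 60 °C, high dilution) should close the ring by intramolecular SN2 with inversion, coming back to the route at 24.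

Step 16 (fragment-joining cross-metathesis). Two hindered olefins must couple while the catalyst is exposed to a vinyl epoxide and a free hydroxyl. Slow turnover could allow homodimerisation of 20, secondary metathesis at C5=C6 or Lewis-acid-promoted opening of the epoxide by the C14 hydroxyl. The fallback builds the chain in the other order, so that the valuable fragment always meets a cheap partner in large excess. It sets out from 20: cross-metathesis with a four-fold excess of diene 9 would give (2R,3S,5R)-1-{(2S,3S)-3-[(1E,3S,4S)-3,4-bis(tert-butyldimethylsilyloxy)hexa-1,5-dienyl]oxiran-2-yl}-3,6-bis(tert-butyldimethylsilyloxy)-5-methylhexan-2-ol F2. A second cross-metathesis of its remaining vinyl group with excess 4 comes back to the route at 21.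

Step 14 (organocatalytic epoxidation). Catalyst control may be eroded by the nearby C14/C15 centres. The δ-hydroxy enal may also isomerise through its iminium/dienamine and be trapped as a cyclic lactol, or the epoxy aldehyde may be opened by the C14 hydroxyl. The fallback uses a hydroxyl-directed epoxidation whose facial sense is fixed by the tartrate. It sets out from 17: cross-metathesis with (Z)-but-2-ene-1,4-diol (second-generation Hoveyda–Grubbs catalyst) would give (2E,5R,6S,8R)-6,9-bis(tert-butyldimethylsilyloxy)-8-methylnon-2-ene-1,5-diol F3. Sharpless asymmetric epoxidation (Ti(OiPr)4, L-(+)-diethyl tartrate, t-BuOOH, 4 Å molecular sieves, CH2Cl2, −20 °C) should then give (2R,3S,5R)-3,6-bis(tert-butyldimethylsilyloxy)-1-[(2S,3S)-3-(hydroxymethyl)oxiran-2-yl]-5-methylhexan-2-ol F4. Primary-selective oxidation (TEMPO, PhI(OAc)2, CH2Cl2) comes back to the route at 19.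

**Further compounds**

F1 | step 18 | (3S,5E,7S,8S,9E,11S,12S,14R,15S,17R)-7,8,15,18-tetrakis(tert-butyldimethylsilyloxy)-14-(chloromethanesulfonyloxy)-11,12-epoxy-3,17-dimethyloctadeca-5,9-dienoic acid | CC(C)(C)[Si](C)(C)OC[C@H](C)C[C@H](O[Si](C)(C)C(C)(C)C)[C@H](OS(=O)(=O)CCl)C[C@@H]1O[C@H]1/C=C/[C@H](O[Si](C)(C)C(C)(C)C)[C@@H](O[Si](C)(C)C(C)(C)C)/C=C/C[C@H](C)CC(=O)O
F2 | step 16 | (2R,3S,5R)-1-{(2S,3S)-3-[(1E,3S,4S)-3,4-bis(tert-butyldimethylsilyloxy)hexa-1,5-dienyl]oxiran-2-yl}-3,6-bis(tert-butyldimethylsilyloxy)-5-methylhexan-2-ol | CC(C)(C)[Si](C)(C)OC[C@H](C)C[C@H](O[Si](C)(C)C(C)(C)C)[C@H](O)C[C@@H]1O[C@H]1/C=C/[C@H](O[Si](C)(C)C(C)(C)C)[C@@H](O[Si](C)(C)C(C)(C)C)C=C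
F3 | step 14 | (2E,5R,6S,8R)-6,9-bis(tert-butyldimethylsilyloxy)-8-methylnon-2-ene-1,5-diol | CC(C)(C)[Si](C)(C)OC[C@H](C)C[C@H](O[Si](C)(C)C(C)(C)C)[C@H](O)C/C=C/CO
F4 | step 14 | (2R,3S,5R)-3,6-bis(tert-butyldimethylsilyloxy)-1-[(2S,3S)-3-(hydroxymethyl)oxiran-2-yl]-5-methylhexan-2-ol | CC(C)(C)[Si](C)(C)OC[C@H](C)C[C@H](O[Si](C)(C)C(C)(C)C)[C@H](O)C[C@@H]1O[C@H]1CO
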